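**Assumption:** the target has no stereogenic centre, so "single enantiomer" is read as the single (2E,6E) geometric isomer drawn; both E olefins are bought with (2E,6E)-farnesol and never touched.

**Retrosynthetic overview**
1. The only ring to build is the γ-lactone. It is closed last from a methyl 3-hydroxybenzoate and formaldehyde by Mg-templated ortho-hydroxymethylation and in-flask acyl C–O closure (proposed new reaction).
2. Key disconnection: the aryl O–CH2 allyl ether bond, made by a regio- and chemoselective Mitsunobu C–O coupling of methyl 3-O-methylgallate (4-OH) with the primary allylic OH of 11-hydroxy-10,11-dihydrofarnesol.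
3. The tertiary carbinol C–O bond comes from terminal-selective Markovnikov hydration (oxymercuration–demercuration) of (2E,6E)-farnesol.
4. Ring order: benzene ring bought, lactone ring formed in step 3; no protecting groups; the ether is made before the lactone so that the template step meets a monophenol with a single free ortho position.

**Route**

Step 1
Reactants: 1 (2E,6E)-farnesol [(2E,6E)-3,7,11-trimethyldodeca-2,6,10-trien-1-ol]
Product: 3 (2E,6E)-3,7,11-trimethyldodeca-2,6-diene-1,11-diol, via 10-acetoxymercurio adduct 2 (not isolated)
Conditions: Hg(OAc)2 (1.0 equiv), THF/H2O 1:1, 0 °C to rt, 1 h; then 3 M NaOH, NaBH4, 0 °C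
Reagents that add atoms: water, O
Why: Markovnikov oxymercuration–demercuration, in which divalent mercury should add fastest to the most accessible terminal isopropylidene olefin (the C2 olefin is deactivated by the allylic oxygen, the C6 olefin is more hindered), water opens the mercurinium ion at the tertiary carbon, and NaBH4 replaces mercury by hydrogen without touching the two E olefins; no stereocentre remains.

Step 2
Reactants: 3 (2E,6E)-3,7,11-trimethyldodeca-2,6-diene-1,11-diol; 4 methyl 3,4-dihydroxy-5-methoxybenzoate (methyl 3-O-methylgallate, 1.3 equiv)
Product: 5 methyl 3-hydroxy-4-{[(2E,6E)-11-hydroxy-3,7,11-trimethyldodeca-2,6-dien-1-yl]oxy}-5-methoxybenzoate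
Conditions: PPh3 (1.2 equiv), diisopropyl azodicarboxylate (DIAD, 1.2 equiv, slow addition), THF, 0 °C to rt
Reagents that add atoms: none
Why: Mitsunobu etherification, in which the more acidic 4-OH (para to the ester) is the one deprotonated and alkylated, only the primary allylic alcohol is activated (the tertiary alcohol cannot undergo SN2), and direct SN2 displacement at the primary allylic carbon keeps the 2E geometry.

Step 3
Reactants: 5 methyl 3-hydroxy-4-{[(2E,6E)-11-hydroxy-3,7,11-trimethyldodeca-2,6-dien-1-yl]oxy}-5-methoxybenzoate
Product: 7 farnesylemefuranone E [4-hydroxy-5-{[(2E,6E)-11-hydroxy-3,7,11-trimethyldodeca-2,6-dien-1-yl]oxy}-6-methoxy-2-benzofuran-1(3H)-one], via hydroxymethyl benzoate 6 (not isolated)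
Conditions: MgCl2 (2.0 equiv), Et3N (4.0 equiv), (CH2O)n (1.5 equiv, portionwise), THF, 65 °C; then 10% aq. citric acid
Reagents that add atoms: paraformaldehyde (reacts as formaldehyde), C=O
Why: Proposed new method: an interrupted Casnati–Skattebøl reaction, in which the chloromagnesium phenoxide of 5 binds formaldehyde and delivers it through the usual six-membered transition state to the only free ortho carbon (C2, also para to OMe) to give the chloromagnesium salicyl alkoxide of 6, which in the known formylation would pass hydride to a second formaldehyde but here sits 5-exo to the neighbouring methyl ester and should lactonize with loss of methoxide faster than that bimolecular Oppenauer step when formaldehyde is kept near stoichiometric; the closest known reactions are the MgCl2/Et3N/paraformaldehyde ortho-formylation of phenols (same C–C bond-forming event) and the spontaneous lactonization of 2-(hydroxymethyl)benzoates to phthalides, and the mild basic conditions leave the doubly ortho-blocked allyl aryl ether, the tertiary alcohol and both E olefins intact.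

**Compound list**

1 | (2E,6E)-farnesol, (2E,6E)-3,7,11-trimethyldodeca-2,6,10-trien-1-ol | OC/C=C(\C)CC/C=C(\C)CCC=C(C)C | starting material
2 | (2E,6E)-10-(acetoxymercurio)-3,7,11-trimethyldodeca-2,6-diene-1,11-diol, racemic at C10, formed in the flask | OC/C=C(\C)CC/C=C(\C)CCC([Hg]OC(C)=O)C(C)(C)O | intermediate
3 | (2E,6E)-3,7,11-trimethyldodeca-2,6-diene-1,11-diol | OC/C=C(\C)CC/C=C(\C)CCCC(C)(C)O | intermediate
4 | methyl 3,4-dihydroxy-5-methoxybenzoate (methyl 3-O-methylgallate) | COC(=O)c1cc(O)c(O)c(OC)c1 | starting material
5 | methyl 3-hydroxy-4-{[(2E,6E)-11-hydroxy-3,7,11-trimethyldodeca-2,6-dien-1-yl]oxy}-5-methoxybenzoate | COC(=O)c1cc(O)c(OC/C=C(\C)CC/C=C(\C)CCCC(C)(C)O)c(OC)c1 | intermediate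
6 | methyl 3-hydroxy-2-(hydroxymethyl)-4-{[(2E,6E)-11-hydroxy-3,7,11-trimethyldodeca-2,6-dien-1-yl]oxy}-5-methoxybenzoate, formed in the flask as its chloromagnesium alkoxide | COC(=O)c1cc(OC)c(OC/C=C(\C)CC/C=C(\C)CCCC(C)(C)O)c(O)c1CO | intermediate
7 | farnesylemefuranone E, 4-hydroxy-5-{[(2E,6E)-11-hydroxy-3,7,11-trimethyldodeca-2,6-dien-1-yl]oxy}-6-methoxy-2-benzofuran-1(3H)-one | COc1cc2c(c(O)c1OC/C=C(\C)CC/C=C(\C)CCCC(C)(C)O)COC2=O | target

**Step count**

Total steps: 3. Longest linear sequence: 3 steps (1 → 3 → 5 → 7).

**Steps most likely to fail, with fallbacks**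

Step 3 (the proposed new step). The chloromagnesium alkoxide of 6 may be oxidised to the aldehyde or condense to diarylmethanes before it lactonizes, and attack at the hindered C2 may be slow. Any untemplated para attack at C6 would give the isomeric phthalide. The fallback uses known chemistry, sets out from 5 and comes back at 7. Compound 5 is subjected to the standard Casnati–Skattebøl ortho-formylation driven to completion (MgCl2, Et3N, excess paraformaldehyde, MeCN, reflux), and the salicylaldehyde methyl 2-formyl-3-hydroxy-4-{[(2E,6E)-11-hydroxy-3,7,11-trimethyldodeca-2,6-dien-1-yl]oxy}-5-methoxybenzoate F3 is isolated. NaBH4 in MeOH at 0 °C then reduces the aldehyde to 6, which closes to the phthalide 7 on stirring with a trace of K2CO3. This replaces the redox-neutral interception by a formylation–reduction sequence through an isolated aldehyde.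

Step 1. Site selectivity may be incomplete, giving C6-olefin hydration or double hydration, and the isomeric diols are close on silica. The reaction is stopped short of full conversion and farnesol is recycled. The fallback sets out from 1 and comes back at 3. NBS in THF/H2O at 0 °C forms the terminal bromohydrin (2E,6E)-10-bromo-3,7,11-trimethyldodeca-2,6-diene-1,11-diol F1 with the well-established terminal selectivity of polyprenyl chains in aqueous medium. Radical debromination with Bu3SnH and AIBN in toluene at 80 °C then gives 3; the C10 radical has no favourable cyclization onto the C6 olefin.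

Step 2. Some alkylation at the 3-OH, double alkylation or SN2′ attack may lower the yield. The fallback sets out from 3 and comes back at 5. MsCl and Et3N in THF at −40 °C followed by LiBr convert only the primary allylic alcohol into the bromide (6E,10E)-12-bromo-2,6,10-trimethyldodeca-6,10-dien-2-ol F2. Williamson alkylation of 4 (1.5 equiv) with F2 and Li2CO3 in DMF at 40 °C then proceeds under acidity control, so only the 4-OH para to the ester is ionised and alkylated, giving 5.

**Further compounds**

F1 | step 1 | (2E,6E)-10-bromo-3,7,11-trimethyldodeca-2,6-diene-1,11-diol, racemic at C10 | OC/C=C(\C)CC/C=C(\C)CCC(Br)C(C)(C)O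
F2 | step 2 | (6E,10E)-12-bromo-2,6,10-trimethyldodeca-6,10-dien-2-ol | BrC/C=C(\C)CC/C=C(\C)CCCC(C)(C)O
F3 | step 3 | methyl 2-formyl-3-hydroxy-4-{[(2E,6E)-11-hydroxy-3,7,11-trimethyldodeca-2,6-dien-1-yl]oxy}-5-methoxybenzoate | COC(=O)c1cc(OC)c(OC/C=C(\C)CC/C=C(\C)CCCC(C)(C)O)c(O)c1C=O
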